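**Retrosynthetic overview**
1. Target 14 ⇐ removal of two MOM ethers from the 5,7-bis(MOM)-6-prenylisoflavone 13.
2. The pyranone C ring is the only ring built, and it is built last: 13 ⇐ 2-hydroxydeoxybenzoin 10 + one carbon from DMF-DMA. Rings A and B are bought.
3. The C6 prenyl ⇐ para-Claisen–Cope rearrangement of aryl prenyl ether 7. The prenyl lands para to the freed OH, between the two MOM ethers, and that OH later becomes O1.
4. 7 ⇐ Mitsunobu prenylation of 5 ⇐ bis-MOM protection of 3 ⇐ Friedel–Crafts acylation of phloroglucinol 1 with 2,3,4-trimethoxyphenylacetic acid 2.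

Assumption: the target has no stereocentre and no E/Z-defined alkene, so "single enantiomer" needs no stereocontrol; 2 is taken as a catalogue compound.

**Route**

Step 1
Reactants: 1 phloroglucinol; 2 2-(2,3,4-trimethoxyphenyl)acetic acid
Product: 3 1-(2,4,6-trihydroxyphenyl)-2-(2,3,4-trimethoxyphenyl)ethan-1-one
Conditions: BF3·Et2O (Lewis acid and solvent), 85 °C, 2 h; aq. NaOAc work-up
Reagents that add atoms: none
Why: BF3-promoted Friedel–Crafts C-acylation of the very nucleophilic, threefold-symmetric phloroglucinol gives one mono-ketone, and no stereocentre is formed.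

Step 2
Reactants: 3 1-(2,4,6-trihydroxyphenyl)-2-(2,3,4-trimethoxyphenyl)ethan-1-one; 4 chloromethyl methyl ether
Product: 5 1-[2-hydroxy-4,6-bis(methoxymethoxy)phenyl]-2-(2,3,4-trimethoxyphenyl)ethan-1-one
Conditions: MOMCl (2.2 equiv), iPr2NEt, CH2Cl2, 0 °C → rt
Reagents that add atoms: chloromethyl methyl ether (4), COCCl
Why: O-alkylation (MOM protection) stops at the bis-ether because the last OH is hydrogen-bonded to the ketone, and since the two ortho OH groups of 3 are equivalent only one bis-ether can form.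

Step 3
Reactants: 5 1-[2-hydroxy-4,6-bis(methoxymethoxy)phenyl]-2-(2,3,4-trimethoxyphenyl)ethan-1-one; 6 3-methylbut-2-en-1-ol
Product: 7 1-[2,4-bis(methoxymethoxy)-6-(3-methylbut-2-en-1-yloxy)phenyl]-2-(2,3,4-trimethoxyphenyl)ethan-1-one
Conditions: PPh3, DIAD, THF, 0 °C → rt
Reagents that add atoms: 3-methylbut-2-en-1-ol (6), CC(C)=CCO
Why: Mitsunobu etherification alkylates the acidic chelated phenol on oxygen under neutral conditions, which avoids base-mediated C-alkylation of the benzylic ketone CH2.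

Step 4
Reactants: 7 1-[2,4-bis(methoxymethoxy)-6-(3-methylbut-2-en-1-yloxy)phenyl]-2-(2,3,4-trimethoxyphenyl)ethan-1-one
Product: 10 1-[6-hydroxy-2,4-bis(methoxymethoxy)-3-(3-methylbut-2-en-1-yl)phenyl]-2-(2,3,4-trimethoxyphenyl)ethan-1-one, via ortho-dienone 8 (not isolated), via para-dienone 9 (not isolated)
Conditions: PhNEt2, 200 °C (sealed tube or microwave), Ar, 2–3 h
Reagents that add atoms: none
Why: A para-Claisen–Cope rearrangement (aromatic Claisen [3,3] shift to the only free ortho carbon, Cope [3,3] shift on to the para carbon, then tautomerisation) delivers a linear prenyl group between the two MOM ethers, as in the same sequence on the corresponding acetophenone.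

Step 5
Reactants: 10 1-[6-hydroxy-2,4-bis(methoxymethoxy)-3-(3-methylbut-2-en-1-yl)phenyl]-2-(2,3,4-trimethoxyphenyl)ethan-1-one; 11 N,N-dimethylformamide dimethyl acetal
Product: 13 5,7-bis(methoxymethoxy)-6-(3-methylbut-2-en-1-yl)-3-(2,3,4-trimethoxyphenyl)-4H-chromen-4-one, via enaminone 12 (not isolated)
Conditions: DMF-DMA (3 equiv), toluene, 95 °C, 4 h
Reagents that add atoms: N,N-dimethylformamide dimethyl acetal (11), COC(OC)N(C)C
Why: Aminomethylenation of the benzylic CH2 followed by intramolecular oxa-Michael addition and loss of Me2NH (the deoxybenzoin isoflavone synthesis) closes the pyranone through the only free OH, which fixes the prenyl group at C6.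

Step 6
Reactants: 13 5,7-bis(methoxymethoxy)-6-(3-methylbut-2-en-1-yl)-3-(2,3,4-trimethoxyphenyl)-4H-chromen-4-one
Product: 14 5,7-dihydroxy-6-(3-methylbut-2-en-1-yl)-3-(2,3,4-trimethoxyphenyl)-4H-chromen-4-one
Conditions: HCl (ca. 1 M in MeOH), rt → 40 °C, monitored by TLC; NaHCO3 quench
Reagents that add atoms: none
Why: Mild acid-catalysed acetal methanolysis removes both MOM groups while the aryl methyl ethers and, at this acidity and temperature, the prenyl alkene are left alone.

**Compound list**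
1 | phloroglucinol (benzene-1,3,5-triol) | Oc1cc(O)cc(O)c1 | starting material
2 | 2-(2,3,4-trimethoxyphenyl)acetic acid | COc1ccc(CC(O)=O)c(OC)c1OC | starting material
3 | 1-(2,4,6-trihydroxyphenyl)-2-(2,3,4-trimethoxyphenyl)ethan-1-one | COc1ccc(CC(=O)c2c(O)cc(O)cc2O)c(OC)c1OC | intermediate
4 | chloromethyl methyl ether (MOMCl) | COCCl | starting material
5 | 1-[2-hydroxy-4,6-bis(methoxymethoxy)phenyl]-2-(2,3,4-trimethoxyphenyl)ethan-1-one | COCOc1cc(O)c(C(=O)Cc2ccc(OC)c(OC)c2OC)c(OCOC)c1 | intermediate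
6 | 3-methylbut-2-en-1-ol (prenol) | CC(C)=CCO | starting material
7 | 1-[2,4-bis(methoxymethoxy)-6-(3-methylbut-2-en-1-yloxy)phenyl]-2-(2,3,4-trimethoxyphenyl)ethan-1-one | COCOc1cc(OCC=C(C)C)c(C(=O)Cc2ccc(OC)c(OC)c2OC)c(OCOC)c1 | intermediate
8 | ortho-dienone, not isolated: 3,5-bis(methoxymethoxy)-6-(2-methylbut-3-en-2-yl)-2-[2-(2,3,4-trimethoxyphenyl)acetyl]cyclohexa-2,4-dien-1-one (racemic, transient sp3 centre) | COCOC1=CC(OCOC)=C(C(=O)Cc2ccc(OC)c(OC)c2OC)C(=O)C1C(C)(C)C=C | intermediate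
9 | para-dienone, not isolated: 3,5-bis(methoxymethoxy)-4-(3-methylbut-2-en-1-yl)-2-[2-(2,3,4-trimethoxyphenyl)acetyl]cyclohexa-2,5-dien-1-one | COCOC1=CC(=O)C(C(=O)Cc2ccc(OC)c(OC)c2OC)=C(OCOC)C1CC=C(C)C | intermediate
10 | 1-[6-hydroxy-2,4-bis(methoxymethoxy)-3-(3-methylbut-2-en-1-yl)phenyl]-2-(2,3,4-trimethoxyphenyl)ethan-1-one | COCOc1cc(O)c(C(=O)Cc2ccc(OC)c(OC)c2OC)c(OCOC)c1CC=C(C)C | intermediate
11 | N,N-dimethylformamide dimethyl acetal | COC(OC)N(C)C | starting material
12 | enaminone, not isolated: 3-(dimethylamino)-1-[6-hydroxy-2,4-bis(methoxymethoxy)-3-(3-methylbut-2-en-1-yl)phenyl]-2-(2,3,4-trimethoxyphenyl)prop-2-en-1-one (alkene geometry not defined; either isomer cyclises) | COCOc1cc(O)c(C(=O)C(=CN(C)C)c2ccc(OC)c(OC)c2OC)c(OCOC)c1CC=C(C)C | intermediate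
13 | 5,7-bis(methoxymethoxy)-6-(3-methylbut-2-en-1-yl)-3-(2,3,4-trimethoxyphenyl)-4H-chromen-4-one | COCOc1cc2occ(-c3ccc(OC)c(OC)c3OC)c(=O)c2c(OCOC)c1CC=C(C)C | intermediate
14 | 5,7-dihydroxy-6-(3-methylbut-2-en-1-yl)-3-(2,3,4-trimethoxyphenyl)-4H-chromen-4-one (achiral) | COc1ccc(-c2coc3cc(O)c(CC=C(C)C)c(O)c3c2=O)c(OC)c1OC | target

**Totals**
Total step count: 6. Longest linear sequence: 6 steps (1/2 → 3 → 5 → 7 → 10 → 13 → 14).

**Steps most likely to fail, with fallbacks**

Step 4 is the weakest. The Claisen intermediate 8 can enolise to the ortho 1,1-dimethylallyl phenol instead of going on to 9, and 7 can lose its prenyl group at 200 °C. The fallback drops the sigmatropic route and installs the prenyl group by cross-coupling. It sets out from 5, which with DMF-DMA (toluene, 95 °C) closes to 5,7-bis(methoxymethoxy)-3-(2,3,4-trimethoxyphenyl)-4H-chromen-4-one F1. Brief cold methanolic HCl (0 °C) removes only the peri, carbonyl-activated 5-O-MOM group and gives 5-hydroxy-7-(methoxymethoxy)-3-(2,3,4-trimethoxyphenyl)-4H-chromen-4-one F2. The chelated 5-OH then directs iodination (BnMe3N+ ICl2−, CaCO3, CH2Cl2/MeOH, rt) to C6, giving 5-hydroxy-6-iodo-7-(methoxymethoxy)-3-(2,3,4-trimethoxyphenyl)-4H-chromen-4-one F3. Stille coupling with tributyl(3-methylbut-2-en-1-yl)stannane (Pd(PPh3)4, DMF, 90 °C) gives 5-hydroxy-7-(methoxymethoxy)-6-(3-methylbut-2-en-1-yl)-3-(2,3,4-trimethoxyphenyl)-4H-chromen-4-one F4. The methanolic HCl of step 6 converts F4 into 14, where the fallback rejoins the route.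

Step 6 is next. Once the 5- and 7-OH groups flanking the prenyl group are free, acid can add either across the double bond to give a 2,2-dimethylchroman, or hydrate the alkene. The fallback uses no protecting groups, so no acid ever meets the C-prenyl phenol. It sets out from 3, which is cyclised (DMF, BF3·Et2O, MsCl, 70 °C) to 5,7-dihydroxy-3-(2,3,4-trimethoxyphenyl)-4H-chromen-4-one F5. Only the non-chelated 7-OH is alkylated (prenyl bromide, K2CO3, acetone, reflux), giving 5-hydroxy-7-(3-methylbut-2-en-1-yloxy)-3-(2,3,4-trimethoxyphenyl)-4H-chromen-4-one F6. Claisen rearrangement (cat. Eu(fod)3, CHCl3, 60 °C) should give 5,7-dihydroxy-8-(2-methylbut-3-en-2-yl)-3-(2,3,4-trimethoxyphenyl)-4H-chromen-4-one F7. Heating F7 in PhNEt2 at 200 °C should move the allyl unit from C8 to C6 by a Cope-type [3,3] shift through the C8-sp3 keto tautomer and give 14 directly. This regiochemical outcome rests on recalled behaviour of 7-O-prenyl-5-hydroxyflavones and is less certain than the main route; regioisomers would be separated by chromatography.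

Step 1 is third. With the electron-rich, ortho-methoxylated acid 2, neat BF3·Et2O at 85 °C can give O-acylation, partial O-demethylation or self-condensation. The fallback is a Hoesch reaction in place of the acid Friedel–Crafts. It sets out from 1, which with commercial 2-(2,3,4-trimethoxyphenyl)acetonitrile, ZnCl2 and HCl gas in Et2O at 0 °C precipitates 1-(2,4,6-trihydroxyphenyl)-2-(2,3,4-trimethoxyphenyl)ethan-1-iminium chloride F8. F8 is filtered off and boiled in water to give 3, where the route continues.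

**Further compounds**
F1 | step 4 | 5,7-bis(methoxymethoxy)-3-(2,3,4-trimethoxyphenyl)-4H-chromen-4-one | COCOc1cc2occ(-c3ccc(OC)c(OC)c3OC)c(=O)c2c(OCOC)c1
F2 | step 4 | 5-hydroxy-7-(methoxymethoxy)-3-(2,3,4-trimethoxyphenyl)-4H-chromen-4-one | COCOc1cc2occ(-c3ccc(OC)c(OC)c3OC)c(=O)c2c(O)c1
F3 | step 4 | 5-hydroxy-6-iodo-7-(methoxymethoxy)-3-(2,3,4-trimethoxyphenyl)-4H-chromen-4-one | COCOc1cc2occ(-c3ccc(OC)c(OC)c3OC)c(=O)c2c(O)c1I
F4 | step 4 | 5-hydroxy-7-(methoxymethoxy)-6-(3-methylbut-2-en-1-yl)-3-(2,3,4-trimethoxyphenyl)-4H-chromen-4-one | COCOc1cc2occ(-c3ccc(OC)c(OC)c3OC)c(=O)c2c(O)c1CC=C(C)C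
F5 | step 6 | 5,7-dihydroxy-3-(2,3,4-trimethoxyphenyl)-4H-chromen-4-one | COc1ccc(-c2coc3cc(O)cc(O)c3c2=O)c(OC)c1OC
F6 | step 6 | 5-hydroxy-7-(3-methylbut-2-en-1-yloxy)-3-(2,3,4-trimethoxyphenyl)-4H-chromen-4-one | COc1ccc(-c2coc3cc(OCC=C(C)C)cc(O)c3c2=O)c(OC)c1OC
F7 | step 6 | 5,7-dihydroxy-8-(2-methylbut-3-en-2-yl)-3-(2,3,4-trimethoxyphenyl)-4H-chromen-4-one | COc1ccc(-c2coc3c(C(C)(C)C=C)c(O)cc(O)c3c2=O)c(OC)c1OC
F8 | step 1 | 1-(2,4,6-trihydroxyphenyl)-2-(2,3,4-trimethoxyphenyl)ethan-1-iminium chloride | COc1ccc(CC(=[NH2+])c2c(O)cc(O)cc2O)c(OC)c1OC.[Cl-]
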